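**Assumption:** the configuration to be made is the one read from the structure, (1R,4R,5R,6S,7R,8R,10S) in germacrane numbering (ring C1–C10, C11–C13 on C7, methyl groups on C4 and C10). These numbers are used for every intermediate, and in the six-membered intermediates "cis" and "trans" refer to the C7 side chain.

## Analysis of the target

The target is a germacranolide: a ten-membered carbocycle (C1–C10) trans-fused at C6/C7 to an α-methylene-γ-butyrolactone (O6–C12(=O)–C11(=C13)–C7). Nine of the ten ring carbons are functionalised: a secondary alcohol at C1, a ketone at C3, a trisubstituted epoxide at C4–C5 whose two ring bonds are cis, the lactone oxygen at C6, the tiglate at C8 and a methyl group at C10. The seven stereocentres form a contiguous block C4–C8 and a vicinal pair C1/C10 (hydroxyl and methyl anti in the zigzag sense). The pair is separated from the block by C2/C3 on one side and C9 on the other, so it cannot easily be set by relay. Sensitive features are the C1 hydroxyl β to the C3 ketone (dehydration, retro-aldol), the epoxy ketone, the Michael-acceptor lactone, and the O8 ester, which can migrate to O6 once that oxygen is free. The difficulty lies in combining a medium ring, which resists end-to-end closure, with dense oxygenation and a remote stereo-pair. The strategy rests on one structural feature. C3 to C8, with the C4 methyl, the C4–C5 epoxide and the three-carbon branch on C7, are the six ring carbons of carvone. C3 and C8, both oxygen-bearing, stand 1,6 across the ring, which is the relationship created when a 1,2-dialkenylcyclohexanol is expanded by four carbons in an oxy-Cope rearrangement.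

## Retrosynthetic reasoning

**37 back to 33.** The O1–benzyl bond is addressed last: 37 is uncovered from its p-methoxybenzyl ether 36, because a free C1 hydroxyl would be oxidised or eliminated in the preceding operations and an oxidative debenzylation tolerates every group of the target. In 36 the O6–C12 acyl bond is cut and C12 is lowered to the alcohol, giving diol ketone 33. The forward reaction must oxidise a primary allylic alcohol beside a secondary one and close the trans lactone. Carrying C12 as a protected alcohol keeps the Michael acceptor out of all organometallic steps.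

**33 back to 27.** Three silicon–oxygen bonds are restored to reach 32. The O8–acyl bond is cut to alcohol 29 and tiglic acid 30, the C8 carbinol is traced to ketone 28, and the ketone to enol methyl ether 27. C3 and C8 both emerge from the ring expansion as enol derivatives; this order releases, reduces and acylates C8 while C3 stays masked as the enol silane.

**27 back to 24 (key disconnection).** In 27 the enol double bonds C2=C3 and C8=C9 are 1,5 to each other through C1–C10. Cutting C1–C10 and re-forming C3–C8 in a retro-[3,3] shift contracts the ring to cyclohexanol 24, with hydroxyl and (Z)-2-alkoxyvinyl on C3 and methoxy and (E)-propenyl on C8.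
- This cut is chosen because it alone turns the medium ring into a common ring with C4–C7 untouched, translates the remote C1/C10 pair into two alkene geometries, and replaces a ring closure by a ring expansion.
- The forward reaction must pass through the chair with both ring bonds equatorial. The Z and E termini then give the anti C1/C10 pair, and the C3 and C8 centres, destroyed in the event, decide its absolute sense.
- The alkoxide is needed because only enolate formation drives an expansion that would otherwise be uphill. O-silylation of the C3 enolate keeps C3 distinguishable from the C8 methyl enol ether.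
- Two details are set straight. The new ring double bonds are trans within the ring but Z by the sequence rule, because of their oxygen substituents. Payne migration is not just unproductive but impossible, since the C3 oxygen and the epoxide oxygen are cis on the six-membered ring.

**24 back to 16 and 20.** The Z enol ether is traced to alkyne 23 (cis semi-reduction). The C2–C3 bond is cut to epoxy ketone 16 and an alkoxyacetylide from dichlorovinyl ether 20, itself from 4-methoxybenzyl alcohol 17 and trichloroethylene 18. An alkyne is preferred to a preformed alkenyl metal because the C3 carbonyl lies between two fully substituted carbons and a linear nucleophile is the surest to reach it. The Z geometry then follows from syn addition of hydrogen. Addition must occur trans to the C7 side chain, which is the face anti to the epoxide oxygen and anti to the C8 propenyl group (axial when the side chain is equatorial). 16 cannot enolise.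

**16 back to 12.** The epoxide C–O bonds are cut to enone 15, and the C6–O bond to enone 12 by way of γ-hydroxy enone 14 and dienol silyl ether 13. Both oxygens enter under control of neighbours: the C6 oxygen anti to the C7 side chain, then the epoxide anti to the bulky C6 silyl ether and hence cis to the side chain. The order follows from 12: its C8 is quaternary, so the enone can enolise only towards C6.

**12 back to 5 and 6.** The propenyl group is an isomerised allyl group (11), the methyl ether comes from tertiary alcohol 10, the C8–O bond is cut to the enolate of allyl ketone 8, and the C8–C9 bond to the kinetic enolate of 5 and allyl bromide 6. Carbon first and oxygen second gives the needed configuration, since each electrophile enters anti to the C7 side chain. Adding a propenyl metal to a C8 ketone would have required attack cis to the side chain and an enolisable 1,2-dione; both are avoided.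

**5 back to 1.** The C12–O bond is cut: 5 comes from alcohol 4, chloride 2 and (S)-carvone 1 by ene-type chlorination of the isopropenyl group and displacement. 1 supplies C7 in the correct absolute configuration, and this centre controls C8, C6, the epoxide and C3 in turn.

## Alternatives that were turned down

**Alternative 1:** The lactone would be annulated last by cutting C7–C11.
- Forward step: the O6 (diethoxyphosphoryl)acetate A2, a ten-membered ring carrying a trans C7–C8 epoxide, is deprotonated. The carbanion attacks C7 from the rear (5-exo), forming C7–C11, closing the lactone and releasing the C8 alkoxide to give phosphono lactone A1. The phosphonate later serves a Horner–Wadsworth–Emmons methylenation.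
- For: C7 is set by a stereospecific SN2 event, O8 is freed exactly where the tiglate is needed, and the methylene group appears only at the end. On this last point it is gentler than the oxidation of step 20.
- Against: the step does not address the ten-membered ring, which A2 presupposes with C1, C4, C5, C6, C8 and C10 in place. A phosphonoacetate anion is a weak nucleophile for an unactivated epoxide, and A2 holds a second epoxide at C4–C5. The alkoxide released in A1 lies 1,3 to the new lactone carbonyl, so translactonisation to the 8,12-olide is likely.
- Comparison: a sound end-game but not a ring synthesis; the steps to A2 would exceed those of the whole carvone sequence.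

**Alternative 2:** The skeleton is cut at C9–C10 into a C6–C9 half and a C10–C5 half.
- Forward step: the two allylic oxygens O8 and O1 are joined by a diisopropylsilylene bridge in diene A4. The second-generation Grubbs catalyst joins the C8 vinyl and C1 isopropenyl groups to give the seven-membered silylene acetal A3 with a Z C9=C10 bond.
- For: the plan is convergent, and silicon-tethered metathesis makes trisubstituted alkenes of defined geometry dependably. In convergence and in reliability of the bond-forming event it is stronger than the chosen route.
- Against: A3 is not yet a ten-membered ring. The carbocycle must still be closed at C5–C6, which also creates C6 without clear control. C10 must then be made by face-selective reduction of C9=C10 beside the C11=C13 and C4=C5 alkenes, and the Z C4=C5 alkene must be epoxidised on the correct face. In A4 the C11=C13 alkene can also enter the metathesis.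
- Comparison: the chosen route delivers the ring, C1 and C10 in one operation and takes the epoxide from the six-membered stage.

**Alternative 3:** The ring is closed across C4–C5 with formation of the epoxide.
- Forward step: a lithium amide enolises the α-chloro ketone of open-chain aldehyde A6 at C4. Aldol addition to the C5 aldehyde and displacement of chloride by the aldolate (Darzens condensation) give the ten-membered cis-epoxy ketone A5.
- For: ring and epoxide are made in one late step with the tiglate and C8 already in place, so the uncertain ketone reduction of step 17 is avoided. A6 can be assembled convergently. On these points it is stronger.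
- Against: it is an end-to-end closure of the least favourable ring size under strong base and high dilution. Enolisation must occur at the hindered C4 and not at C2, where the enolate would expel the C1 silyloxy group. The α-alkoxy aldehyde can epimerise and the tiglate can be deprotonated. The cis geometry and absolute sense at C4/C5 would depend on an unpredictable macrocyclic transition state, and A6 needs five stereocentres from acyclic control.
- Comparison: the chosen route offers an epoxide whose cis geometry is guaranteed by the six-membered ring and a ring formation without entropic penalty.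

Key step: step 15

## Route

**Step 1**
Reactants: 1 (S)-carvone
Product: 2 (S)-10-chlorocarvone
Conditions: Ca(OCl)2, CO2 (s), CH2Cl2/H2O, 0 °C
Reagents that add atoms: calcium hypochlorite, [Ca+2].[O-]Cl.[O-]Cl
Why: Hypochlorous acid formed in situ chlorinates the electron-rich 1,1-disubstituted alkene in an ene-type reaction with allylic transposition, while the electron-poor enone is untouched; C7 is not involved.

**Step 2**
Reactants: 2 (S)-10-chlorocarvone
Product: 4 (S)-10-hydroxycarvone, via (S)-10-acetoxycarvone 3 (not isolated)
Conditions: KOAc, NaI (cat.), DMF, 60 °C; then MeOH, K2CO3 (cat.), rt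
Reagents that add atoms: potassium acetate, CC(=O)[O-].[K+]
Why: SN2 displacement of the primary allylic chloride by acetate (iodide catalysis) and transesterification of acetate 3 with methanol free the C12 hydroxyl without touching the enone.

**Step 3**
Reactants: 4 (S)-10-hydroxycarvone
Product: 5 (S)-10-(tert-butyldimethylsilyloxy)carvone
Conditions: TBSCl, imidazole, DMF, rt
Reagents that add atoms: tert-butyldimethylsilyl chloride, CC(C)(C)[Si](C)(C)Cl
Why: Standard silylation of a primary allylic alcohol; the silyl ether tolerates amide bases, peroxides and organolithium reagents and is removed with the other silyl groups in step 19.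

**Step 4**
Reactants: 5 (S)-10-(tert-butyldimethylsilyloxy)carvone; 6 allyl bromide
Product: 8 α′-allyl enone, via lithium dienolate 7 (not isolated)
Conditions: LiN(iPr)2, THF, −78 °C; allyl bromide, DMPU, −78 → −20 °C
Reagents that add atoms: allyl bromide (6), C=CCBr
Why: Kinetic deprotonation at the α′-carbon C8 gives cross-conjugated dienolate 7, which is C-alkylated anti to the C7 side chain (enolate alkylation); the C8 configuration is erased again in step 5.

**Step 5**
Reactants: 8 α′-allyl enone
Product: 10 tertiary α-hydroxy ketone, via lithium enolate 9 (not isolated)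
Conditions: LiN(iPr)2, THF, −78 °C; 2-(phenylsulfonyl)-3-phenyloxaziridine, −78 → −40 °C; H2O
Reagents that add atoms: 2-(phenylsulfonyl)-3-phenyloxaziridine, O=S(=O)(N1OC1c1ccccc1)c1ccccc1
Why: The tetrasubstituted enolate 9 is hydroxylated by the N-sulfonyloxaziridine (electrophilic enolate oxidation); the C7 side chain, held pseudo-axial by allylic strain with the C8 allyl group, shields one face, so oxygen enters trans to it and the allyl group ends cis, as C8 requires.

**Step 6**
Reactants: 10 tertiary α-hydroxy ketone
Product: 11 C8 methyl ether
Conditions: MeOTf, 2,6-di-tert-butyl-4-methylpyridine, CH2Cl2, rt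
Reagents that add atoms: methyl triflate, COS(=O)(=O)C(F)(F)F
Why: O-methylation of the hindered tertiary alcohol with methyl triflate and a non-nucleophilic pyridine avoids alkoxide formation next to the ketone, so neither an α-ketol shift nor C-methylation can occur.

**Step 7**
Reactants: 11 C8 methyl ether
Product: 12 (E)-propenyl enone
Conditions: RuHCl(CO)(PPh3)3 (5 mol %), toluene, 80 °C
Reagents that add atoms: none
Why: A ruthenium hydride moves the monosubstituted terminal alkene by one position (hydrometalation and β-hydride elimination); the quaternary C8 stops further migration and strongly favours the E isomer, and the 1,1-disubstituted C11=C13 alkene reacts much more slowly.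

**Step 8**
Reactants: 12 (E)-propenyl enone
Product: 13 silyl dienol ether
Conditions: TBSOTf, Et3N, CH2Cl2, 0 °C
Reagents that add atoms: tert-butyldimethylsilyl triflate, CC(C)(C)[Si](C)(C)OS(=O)(=O)C(F)(F)F
Why: With no hydrogen left on C8, O-silylation and amine deprotonation can occur only at the γ-carbon C6, giving the linear 1-silyloxy-1,3-diene (soft enolisation of an enone).

**Step 9**
Reactants: 13 silyl dienol ether
Product: 14 γ-hydroxy enone
Conditions: mCPBA (1.05 equiv), CH2Cl2, −40 → 0 °C; aq. NaHCO3 work-up
Reagents that add atoms: 3-chloroperbenzoic acid, OOC(=O)c1cccc(Cl)c1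
Why: The peracid attacks the distal C5=C6 bond of the dienol ether, its most accessible nucleophilic π-bond, and the epoxide is opened by the silyloxy group to give the γ-hydroxy enone (vinylogous Rubottom oxidation, as in the 6-hydroxylation of steroidal 3,5-dienol ethers); attack anti to the adjacent C7 side chain places the C6 hydroxyl trans to it.

**Step 10**
Reactants: 14 γ-hydroxy enone
Product: 15 C6 silyl ether enone
Conditions: TBSOTf, 2,6-lutidine, CH2Cl2, −78 °C
Reagents that add atoms: tert-butyldimethylsilyl triflate, CC(C)(C)[Si](C)(C)OS(=O)(=O)C(F)(F)F
Why: Silyl triflate and a pyridine base silylate the hindered secondary allylic alcohol at low temperature; the bulky C6 silyl ether is the steering group for step 11.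

**Step 11**
Reactants: 15 C6 silyl ether enone
Product: 16 epoxy ketone
Conditions: t-BuOOH, benzyltrimethylammonium hydroxide (cat.), THF, 0 °C
Reagents that add atoms: tert-butyl hydroperoxide, CC(C)(C)OO
Why: Conjugate addition of the hydroperoxide anion to C5 and closure of the enolate onto oxygen (Weitz–Scheffer epoxidation) occur anti to the adjacent C6 silyloxy group, which places the epoxide oxygen cis to the C7 side chain; the product has no enolisable hydrogen.

**Step 12**
Reactants: 17 4-methoxybenzyl alcohol; 18 trichloroethylene
Product: 20 (E)-1,2-dichlorovinyl 4-methoxybenzyl ether, via potassium 4-methoxybenzyl oxide 19 (not isolated)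
Conditions: KH, THF, 0 °C; trichloroethylene, −50 °C → rt
Reagents that add atoms: trichloroethylene (18), ClC=C(Cl)Cl
Why: Alkoxide 19 adds to dichloroacetylene formed from trichloroethylene by elimination, and trans protonation gives the E dichloroenol ether (addition–elimination route to 1,2-dichlorovinyl ethers).

**Step 13**
Reactants: 20 (E)-1,2-dichlorovinyl 4-methoxybenzyl ether; 16 epoxy ketone
Product: 23 alkoxyethynyl carbinol, via chloroethynyl ether 21 (not isolated), via lithium alkoxyacetylide 22 (not isolated)
Conditions: 20, n-BuLi (2.2 equiv per 20), THF, −78 → −40 °C; then 16, −78 → −20 °C; H2O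
Reagents that add atoms: (E)-1,2-dichlorovinyl 4-methoxybenzyl ether (20), COc1ccc(CO/C(Cl)=C\Cl)cc1
Why: Butyllithium converts 20 by elimination to chloroalkyne 21 and by chlorine–lithium exchange to acetylide 22, a slim nucleophile able to reach the non-enolisable C3 carbonyl between two fully substituted carbons (alkoxyacetylide addition to a ketone). Attack anti to the epoxide oxygen and to the axial C8 propenyl group places the alkynyl group trans and the hydroxyl cis to the C7 side chain.

**Step 14**
Reactants: 23 alkoxyethynyl carbinol
Product: 24 1,2-dialkenylcyclohexanol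
Conditions: H2 (1 atm), Pd/CaCO3 poisoned with Pb(OAc)2 (Lindlar catalyst), quinoline, EtOAc, rt
Reagents that add atoms: none
Why: Syn addition of hydrogen on poisoned palladium stops at the alkene and gives the Z enol ether (semi-hydrogenation of an alkoxyethynyl carbinol); the other alkenes, the epoxide and the benzyl ether are not reduced, and amine is kept present because the product is acid-labile.

**Step 15**
Reactants: 24 1,2-dialkenylcyclohexanol
Product: 27 ten-membered bis-enol ether, via potassium alkoxide 25 (not isolated), via potassium enolate 26 (not isolated)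
Conditions: KN(SiMe3)2 (1.3 equiv), 18-crown-6, THF, −78 → 0 °C; then TBSCl, −78 °C → rt
Reagents that add atoms: tert-butyldimethylsilyl chloride, CC(C)(C)[Si](C)(C)Cl
Why: Deprotonation of the tertiary C3 hydroxyl gives alkoxide 25, whose crown-separated oxyanion weakens the C3–C8 bond and triggers a [3,3]-sigmatropic shift across C1=C2–C3–C8–C9=C10 (anionic oxy-Cope rearrangement; closest known type: ring expansion of trans-1,2-dialkenylcyclohexanols to cyclodec-5-enones), and the resulting enolate 26 is silylated on oxygen. The ten-membered ring is formed by four-atom ring expansion, not by end-to-end closure: C1–C10 is made inside a six-centre chair transition state while the C3–C8 ring bond breaks. With the two alkenyl groups trans, that chair carries both ring bonds (C3–C4 and C8–C7) equatorial, so the new C2=C3 and C8=C9 bonds have the ring carbons trans (Z by the sequence rule because of their oxygen substituents). C1 is controlled by the Z geometry of the alkoxyvinyl group, which places the benzyloxy group axial in the chair, and C10 by the E geometry of the propenyl group, which places the methyl equatorial; the result is the anti C1/C10 pair. Its absolute sense is controlled by the C3 and C8 centres, which select one of the two mirror-image chairs and are destroyed in the step; tracing the chair shows that the configuration of 24 leads to the C1 and C10 configurations of 37. The step needs chair-over-boat selectivity, secured by the trans arrangement that lets the termini meet without strain, and it needs the cyclohexane chair with both alkenyl groups equatorial, which places the C7 side chain and O6 axial but should lie close in energy to the other chair, since that one has both alkenyl groups axial. Payne migration cannot interfere because the C3 oxygen and the epoxide oxygen are cis, and 24 has no acidic C–H that the base could attack instead. Silylation at −78 °C is required before enolate 26 can expel the β-benzyloxy group at C1.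

**Step 16**
Reactants: 27 ten-membered bis-enol ether
Product: 28 C8 ketone
Conditions: oxalic acid (10 mol %), THF/H2O, 0 °C
Reagents that add atoms: water, O
Why: C-protonation at C9 of the electron-rich methyl enol ether, addition of water to the oxocarbenium ion and loss of methanol give the C8 ketone (enol ether hydrolysis); the C3 enol silane is less basic, its double bond being flanked by the epoxide and the C1 ether oxygen, and is shielded by the silyl group.

**Step 17**
Reactants: 28 C8 ketone
Product: 29 C8 alcohol
Conditions: LiBH(s-Bu)3, THF, −78 °C; H2O
Reagents that add atoms: none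
Why: The bulky borohydride should attack the C8 carbonyl from the outer face of the ring, anti to the C7–C6 bond in the conformer with H7 turned towards C9 (Felkin-type approach), which gives the alcohol with O8 anti to O6 along C6–C7–C8 (8R in the target). The low temperature protects the α-stereocentre C7.

**Step 18**
Reactants: 29 C8 alcohol; 30 tiglic acid
Product: 32 C8 tiglate, via mixed anhydride 31 (not isolated)
Conditions: tiglic acid, 2,4,6-trichlorobenzoyl chloride, Et3N, toluene, rt; then 29, DMAP, rt → 40 °C
Reagents that add atoms: tiglic acid (30), C/C=C(\C)C(=O)O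
Why: The acid is activated as mixed anhydride 31 and transferred to the hindered secondary alcohol by DMAP (Yamaguchi esterification); the E geometry of the tiglate is the stable one and is retained.

**Step 19**
Reactants: 32 C8 tiglate
Product: 33 diol ketone
Conditions: HF·pyridine, pyridine, THF, 0 °C → rt
Reagents that add atoms: none
Why: Buffered fluoride cleaves the enol silane, which frees the C3 ketone with C2 becoming CH2, and both silyl ethers; the slightly acidic medium avoids O8 to O6 acyl migration and β-elimination at C1, which a basic fluoride source could cause.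

**Step 20**
Reactants: 33 diol ketone
Product: 36 O1-protected lactone, via hydroxy enal 34 (not isolated), via lactol 35 (not isolated)
Conditions: TEMPO (20 mol %), PhI(OAc)2, CH2Cl2, rt
Reagents that add atoms: none
Why: The oxoammonium species oxidises the primary allylic alcohol to enal 34, which closes with the C6 hydroxyl to five-membered lactol 35 and is oxidised again to the lactone (oxidative lactonisation of a 1,4-diol); secondary alcohols react much more slowly and O1 is still protected.

**Step 21**
Reactants: 36 O1-protected lactone
Product: 37 target
Conditions: DDQ, CH2Cl2/pH 7 phosphate buffer, 0 °C → rt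
Reagents that add atoms: none
Why: Hydride abstraction from the electron-rich benzyl ether by the quinone and hydrolysis of the oxocarbenium ion (oxidative debenzylation) free the C1 hydroxyl under neutral conditions that leave ester, lactone, epoxide and β-hydroxy ketone intact.

## Compound list

1 | (S)-carvone, (5S)-2-methyl-5-(prop-1-en-2-yl)cyclohex-2-en-1-one | CC1=CC[C@@H](CC1=O)C(C)=C | starting material
2 | (S)-10-chlorocarvone, (5S)-5-(3-chloroprop-1-en-2-yl)-2-methylcyclohex-2-en-1-one | CC1=CC[C@@H](CC1=O)C(=C)CCl | intermediate
3 | (S)-10-acetoxycarvone | CC1=CC[C@@H](CC1=O)C(=C)COC(C)=O | intermediate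
4 | (S)-10-hydroxycarvone | CC1=CC[C@@H](CC1=O)C(=C)CO | intermediate
5 | (S)-10-(tert-butyldimethylsilyloxy)carvone | CC1=CC[C@@H](CC1=O)C(=C)CO[Si](C)(C)C(C)(C)C | intermediate
6 | allyl bromide | C=CCBr | starting material
7 | lithium cross-conjugated dienolate of 5 (C3–OLi, C3=C8, C4=C5) | CC1=CC[C@@H](C=C1O[Li])C(=C)CO[Si](C)(C)C(C)(C)C | intermediate
8 | α′-allyl enone: 5 with an allyl group on C8 trans to the C7 side chain | C=CC[C@@H]1[C@@H](C(=C)CO[Si](C)(C)C(C)(C)C)CC=C(C)C1=O | intermediate
9 | lithium enolate of 8 (C3–OLi, tetrasubstituted C3=C8) | C=CCC1=C(O[Li])C(C)=CC[C@@H]1C(=C)CO[Si](C)(C)C(C)(C)C | intermediate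
10 | tertiary α-hydroxy ketone: C8 bears OH (trans to the C7 side chain) and allyl (cis) | C=CC[C@@]1(O)[C@@H](C(=C)CO[Si](C)(C)C(C)(C)C)CC=C(C)C1=O | intermediate
11 | C8 methyl ether: C8 bears OMe (trans) and allyl (cis) | C=CC[C@@]1(OC)[C@@H](C(=C)CO[Si](C)(C)C(C)(C)C)CC=C(C)C1=O | intermediate
12 | (E)-propenyl enone: C8 bears OMe (trans) and (E)-prop-1-enyl (cis) | C/C=C/[C@@]1(OC)[C@@H](C(=C)CO[Si](C)(C)C(C)(C)C)CC=C(C)C1=O | intermediate
13 | silyl dienol ether: C3(OTBS)=C4(Me)–C5=C6 diene, C7 and C8 as in 12 | C/C=C/[C@@]1(OC)[C@@H](C(=C)CO[Si](C)(C)C(C)(C)C)C=CC(C)=C1O[Si](C)(C)C(C)(C)C | intermediate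
14 | γ-hydroxy enone: C6–OH trans to the C7 side chain | C/C=C/[C@@]1(OC)[C@@H](C(=C)CO[Si](C)(C)C(C)(C)C)[C@H](O)C=C(C)C1=O | intermediate
15 | C6 silyl ether enone: C6–OTBS trans to the C7 side chain | C/C=C/[C@@]1(OC)[C@@H](C(=C)CO[Si](C)(C)C(C)(C)C)[C@H](O[Si](C)(C)C(C)(C)C)C=C(C)C1=O | intermediate
16 | epoxy ketone: C4–C5 epoxide oxygen cis to the C7 side chain and trans to C6–OTBS | C/C=C/[C@@]1(OC)[C@@H](C(=C)CO[Si](C)(C)C(C)(C)C)[C@H](O[Si](C)(C)C(C)(C)C)[C@H]2O[C@@]2(C)C1=O | intermediate
17 | 4-methoxybenzyl alcohol | COc1ccc(CO)cc1 | starting material
18 | trichloroethylene | ClC=C(Cl)Cl | starting material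
19 | potassium 4-methoxybenzyl oxide | COc1ccc(CO[K])cc1 | intermediate
20 | (E)-1,2-dichlorovinyl 4-methoxybenzyl ether | COc1ccc(CO/C(Cl)=C\Cl)cc1 | intermediate
21 | chloroethynyl 4-methoxybenzyl ether | COc1ccc(COC#CCl)cc1 | intermediate
22 | lithium (4-methoxybenzyloxy)acetylide | COc1ccc(COC#C[Li])cc1 | intermediate
23 | alkoxyethynyl carbinol: C3 bears OH (cis to the C7 side chain and to the epoxide oxygen) and (4-methoxybenzyloxy)ethynyl (trans) | C/C=C/[C@@]1(OC)[C@@H](C(=C)CO[Si](C)(C)C(C)(C)C)[C@H](O[Si](C)(C)C(C)(C)C)[C@H]2O[C@@]2(C)[C@]1(O)C#COCc1ccc(OC)cc1 | intermediate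
24 | 1,2-dialkenylcyclohexanol: C3 OH (cis) and (Z)-2-(4-methoxybenzyloxy)vinyl (trans); C4–C5 epoxide (oxygen cis), C4 methyl; C6 OTBS (trans); C7 3-(TBS-oxy)prop-1-en-2-yl; C8 OMe (trans) and (E)-prop-1-enyl (cis) | C/C=C/[C@@]1(OC)[C@@H](C(=C)CO[Si](C)(C)C(C)(C)C)[C@H](O[Si](C)(C)C(C)(C)C)[C@H]2O[C@@]2(C)[C@]1(O)/C=C\OCc1ccc(OC)cc1 | intermediate
25 | potassium C3 alkoxide of 24 | C/C=C/[C@@]1(OC)[C@@H](C(=C)CO[Si](C)(C)C(C)(C)C)[C@H](O[Si](C)(C)C(C)(C)C)[C@H]2O[C@@]2(C)[C@]1(O[K])/C=C\OCc1ccc(OC)cc1 | intermediate
26 | potassium C3 enolate of the ten-membered ring (C2=C3, C8=C9 enol methyl ether) | C=C(CO[Si](C)(C)C(C)(C)C)[C@@H]1/C(OC)=C/[C@H](C)[C@H](OCc2ccc(OC)cc2)/C=C(\O[K])[C@]2(C)O[C@@H]2[C@H]1O[Si](C)(C)C(C)(C)C | intermediate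
27 | ten-membered bis-enol ether: C2=C3 enol TBS ether and C8=C9 enol methyl ether (both Z by the sequence rule, ring carbons trans), C1 OPMB and C10 methyl anti, C4–C5 cis-epoxide, C6 OTBS, C7 3-(TBS-oxy)prop-1-en-2-yl | C=C(CO[Si](C)(C)C(C)(C)C)[C@@H]1/C(OC)=C/[C@H](C)[C@H](OCc2ccc(OC)cc2)/C=C(\O[Si](C)(C)C(C)(C)C)[C@]2(C)O[C@@H]2[C@H]1O[Si](C)(C)C(C)(C)C | intermediate
28 | C8 ketone with C3 enol TBS ether | C=C(CO[Si](C)(C)C(C)(C)C)[C@@H]1C(=O)C[C@H](C)[C@H](OCc2ccc(OC)cc2)/C=C(\O[Si](C)(C)C(C)(C)C)[C@]2(C)O[C@@H]2[C@H]1O[Si](C)(C)C(C)(C)C | intermediate
29 | C8 alcohol (O8 anti to O6; 8R in the target sense) | C=C(CO[Si](C)(C)C(C)(C)C)[C@@H]1[C@H](O)C[C@H](C)[C@H](OCc2ccc(OC)cc2)/C=C(\O[Si](C)(C)C(C)(C)C)[C@]2(C)O[C@@H]2[C@H]1O[Si](C)(C)C(C)(C)C | intermediate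
30 | tiglic acid, (E)-2-methylbut-2-enoic acid | C/C=C(\C)C(=O)O | starting material
31 | tiglic 2,4,6-trichlorobenzoic anhydride | C/C=C(\C)C(=O)OC(=O)c1c(Cl)cc(Cl)cc1Cl | intermediate
32 | C8 tiglate with C3 enol TBS ether, O6 and O12 TBS, O1 PMB | C=C(CO[Si](C)(C)C(C)(C)C)[C@@H]1[C@H](OC(=O)/C(C)=C/C)C[C@H](C)[C@H](OCc2ccc(OC)cc2)/C=C(\O[Si](C)(C)C(C)(C)C)[C@]2(C)O[C@@H]2[C@H]1O[Si](C)(C)C(C)(C)C | intermediate
33 | diol ketone: C3 ketone, free 6-OH and 12-OH, O8 tiglate, O1 PMB | C=C(CO)[C@@H]1[C@H](OC(=O)/C(C)=C/C)C[C@H](C)[C@H](OCc2ccc(OC)cc2)CC(=O)[C@]2(C)O[C@@H]2[C@H]1O | intermediate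
34 | hydroxy enal (C12 aldehyde, free 6-OH) | C=C(C=O)[C@@H]1[C@H](OC(=O)/C(C)=C/C)C[C@H](C)[C@H](OCc2ccc(OC)cc2)CC(=O)[C@]2(C)O[C@@H]2[C@H]1O | intermediate
35 | lactol (C12 hemiacetal, both anomers) | C=C1C(O)O[C@H]2[C@H]1[C@H](OC(=O)/C(C)=C/C)C[C@H](C)[C@H](OCc3ccc(OC)cc3)CC(=O)[C@]4(C)O[C@H]24 | intermediate
36 | 1-O-(4-methoxybenzyl) derivative of the target | C=C1C(=O)O[C@H]2[C@H]1[C@H](OC(=O)/C(C)=C/C)C[C@H](C)[C@H](OCc3ccc(OC)cc3)CC(=O)[C@]4(C)O[C@H]24 | intermediate
37 | target, (1R,4R,5R,6S,7R,8R,10S) in germacrane numbering | C=C1C(=O)O[C@H]2[C@H]1[C@H](OC(=O)/C(C)=C/C)C[C@H](C)[C@H](O)CC(=O)[C@]1(C)O[C@H]21 | target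

## Step count and least certain steps

Total step count: 21 (20 on the main line and one for dichlorovinyl ether 20). Longest linear sequence: 20 steps from 1 to 37 (steps 1–11 and 13–21).

**Step 15 (key step).** Two processes may spoil it. The rearrangement needs the cyclohexane chair with both alkenyl groups equatorial, which carries the C7 side chain and O6 axial, so the shift may be slow and decomposition on warming may take over. Also, enolate 26 carries a benzyloxy group in the β-position, and elimination of the C1 alkoxide before silylation would destroy C1. Fallback, from 24: the rearrangement is run without base as a thermal oxy-Cope rearrangement (o-dichlorobenzene, a trace of Et3N, about 170 °C, sealed tube). The enol formed tautomerises to the ketone, so no enolate appears, and the product should be the C3 ketone with C8 enol methyl ether F1. Soft enolisation (TBSOTf, Et3N, CH2Cl2, −78 °C), which can only go towards C2 and normally gives the enol silane with C1 cis to oxygen, returns the route at 27.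

**Step 9.** Oxidation may occur at the wrong π-bond: the tetrasubstituted C3=C4 enol ether bond (hydroxylation at C4) or the C11=C13 alkene may compete with C5=C6. Fallback, from 13: photo-oxygenation (O2, tetraphenylporphyrin, hν, CH2Cl2, −78 °C) adds singlet oxygen across C3 and C6 in a [4+2] cycloaddition, which fixes the regiochemistry, on the face trans to the C7 side chain, to give endoperoxide F2. Reduction of the O–O bond with thiourea in MeOH and loss of silanol returns the route at 14.

**Step 11.** Facial selectivity may be poor, because the C6 silyloxy group steers the hydroperoxide to the face cis to the C7 side chain while the side chain itself favours the other face. Fallback, from 15: 1,2-reduction (NaBH4, CeCl3, MeOH, −78 °C; Luche reduction), with hydride entering anti to the axial C8 propenyl group, should give allylic alcohol F3 with the C3 hydroxyl cis to the side chain. Hydroxyl-directed epoxidation (VO(acac)2, t-BuOOH, CH2Cl2) delivers oxygen to the same face, now reinforced by the C6 silyl ether, to give epoxy alcohol F4. Oxidation with Dess–Martin periodinane returns the route at 16.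

**Step 16.** Three processes threaten it: loss of the C3 enol silane together with the methyl enol ether, transannular attack of the nucleophilic C2 on the C8 oxocarbenium ion, and migration of the C11=C13 double bond into conjugation (with loss of C7) once the ketone is free. Fallback, from 27: both enol ethers are hydrolysed on purpose (0.5 M HCl, THF/H2O, 0 °C) to diketone F5. The ketones are then told apart by size: LiBH(s-Bu)3 at −78 °C should reduce C8 (neighbours CH and CH2) in preference to C3 (one neighbour fully substituted) to give keto alcohol F6. Yamaguchi esterification with 30 gives keto tiglate F7, and HF·pyridine returns the route at 33.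

**Step 17.** Hydride may be delivered to the wrong face, since the preferred conformation around C7–C8 of a ten-membered ring cannot be predicted with confidence and the 8S alcohol may dominate. Fallback, from 28: the reduction is accepted as it comes and the 8-epi alcohol F8 is esterified with inversion (30, PPh3, diisopropyl azodicarboxylate, toluene; Mitsunobu reaction), which returns the route at 32 and makes step 18 unnecessary.

## Further compounds

F1 | step 15 | C3 ketone with C8 enol methyl ether (ten-membered ring, O1 PMB, O6 and O12 TBS) | C=C(CO[Si](C)(C)C(C)(C)C)[C@@H]1/C(OC)=C/[C@H](C)[C@H](OCc2ccc(OC)cc2)CC(=O)[C@]2(C)O[C@@H]2[C@H]1O[Si](C)(C)C(C)(C)C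
F2 | step 9 | 3,6-endoperoxide of 13 (peroxide bridge trans to the C7 side chain) | C/C=C/[C@@]1(OC)[C@@H](C(=C)CO[Si](C)(C)C(C)(C)C)[C@H]2C=C(C)[C@]1(O[Si](C)(C)C(C)(C)C)OO2
F3 | step 11 | allylic alcohol from 15 (C3–OH cis to the C7 side chain) | C/C=C/[C@@]1(OC)[C@@H](C(=C)CO[Si](C)(C)C(C)(C)C)[C@H](O[Si](C)(C)C(C)(C)C)C=C(C)[C@H]1O
F4 | step 11 | epoxy alcohol (C3–OH and epoxide oxygen cis to the C7 side chain) | C/C=C/[C@@]1(OC)[C@@H](C(=C)CO[Si](C)(C)C(C)(C)C)[C@H](O[Si](C)(C)C(C)(C)C)[C@H]2O[C@@]2(C)[C@H]1O
F5 | step 16 | 3,8-diketone (O1 PMB, O6 and O12 TBS) | C=C(CO[Si](C)(C)C(C)(C)C)[C@@H]1C(=O)C[C@H](C)[C@H](OCc2ccc(OC)cc2)CC(=O)[C@]2(C)O[C@@H]2[C@H]1O[Si](C)(C)C(C)(C)C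
F6 | step 16 | 3-keto 8-alcohol | C=C(CO[Si](C)(C)C(C)(C)C)[C@@H]1[C@H](O)C[C@H](C)[C@H](OCc2ccc(OC)cc2)CC(=O)[C@]2(C)O[C@@H]2[C@H]1O[Si](C)(C)C(C)(C)C
F7 | step 16 | 3-keto 8-tiglate | C=C(CO[Si](C)(C)C(C)(C)C)[C@@H]1[C@H](OC(=O)/C(C)=C/C)C[C@H](C)[C@H](OCc2ccc(OC)cc2)CC(=O)[C@]2(C)O[C@@H]2[C@H]1O[Si](C)(C)C(C)(C)C
F8 | step 17 | 8-epi alcohol (C8 epimer of 29) | C=C(CO[Si](C)(C)C(C)(C)C)[C@@H]1[C@@H](O)C[C@H](C)[C@H](OCc2ccc(OC)cc2)/C=C(\O[Si](C)(C)C(C)(C)C)[C@]2(C)O[C@@H]2[C@H]1O[Si](C)(C)C(C)(C)C
A1 | alternative 1 | α-(diethoxyphosphoryl) γ-lactone with free C8 hydroxyl (O1 TBS, C3 dioxolane) | CCOP(=O)(OCC)[C@H]1C(=O)O[C@H]2[C@H]1[C@H](O)C[C@H](C)[C@H](O[Si](C)(C)C(C)(C)C)CC1(OCCO1)[C@]1(C)O[C@H]21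
A2 | alternative 1 | O6 (diethoxyphosphoryl)acetate of the ten-membered ring with C4–C5 and trans C7–C8 epoxides | CCOP(=O)(OCC)CC(=O)O[C@H]2[C@H]3O[C@@H]3C[C@H](C)[C@H](O[Si](C)(C)C(C)(C)C)CC1(OCCO1)[C@]1(C)O[C@H]21
A3 | alternative 2 | seven-membered diisopropylsilylene acetal with Z C9=C10 | CC1=C[C@H]([C@H](COCc2ccc(OC)cc2)C(=C)CO[Si](C)(C)C(C)(C)C)O[Si](C(C)C)(C(C)C)O[C@@H]1CC1(OCCO1)/C(C)=C\I
A4 | alternative 2 | diisopropylsilylene-bridged diene (C8 vinyl, C1 isopropenyl) | C=C[C@H]([C@H](COCc1ccc(OC)cc1)C(=C)CO[Si](C)(C)C(C)(C)C)O[Si](C(C)C)(C(C)C)O[C@@H](C(C)=C)CC1(OCCO1)/C(C)=C\I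
A5 | alternative 3 | ten-membered cis-epoxy ketone (O6 PMB, O1 and O12 TBS, O8 tiglate) | C=C(CO[Si](C)(C)C(C)(C)C)[C@@H]1[C@H](OC(=O)/C(C)=C/C)C[C@H](C)[C@H](O[Si](C)(C)C(C)(C)C)CC(=O)[C@]2(C)O[C@@H]2[C@H]1OCc1ccc(OC)cc1
A6 | alternative 3 | open-chain C4 chloro ketone C5 aldehyde (either configuration at C4) | C=C(CO[Si](C)(C)C(C)(C)C)[C@H]([C@H](OC(=O)/C(C)=C/C)C[C@H](C)[C@H](O[Si](C)(C)C(C)(C)C)CC(=O)C(C)Cl)[C@@H](C=O)OCc1ccc(OC)cc1
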